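**Plan**

- Retrosynthesis: the two acids are masked as tert-butyl esters. Both C4–Cβ bonds (rings A and B to their propanoate chains; Cβ is the chain carbon on the ring) are then cut together, leaving a 4,4'-diboronate and two acrylates. The two C4–B bonds go back to C4–H, and the C1–O bond of the diaryl ether is cut last.
- Forward: Ullmann union of the two C6 rings, double C–H borylation, double rhodium conjugate addition that attaches both chains in one operation, then ester acidolysis. No ring is formed.
- Enabling feature: on each benzene ring C1 bears the bridging oxygen and C2/C6 bear methoxy groups. C3–H and C5–H therefore each have a methoxy neighbour and only C4–H has none, and C4 is the carbon that carries the chain. The two-fold symmetry lets rings A and B react alike.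
- Stereochemistry: none to set; the target has no stereocentre and no stereogenic double bond.

Key step: step 3

Remark: 2-iodo-1,3-dimethoxybenzene is taken as the commercial halide partner because the iodide is the most reactive halide in copper-mediated etherification; in step 2 each diboron molecule is counted as delivering one boryl group.

**Step 1**
Reactants: 1 2,6-dimethoxyphenol; 2 2-iodo-1,3-dimethoxybenzene
Product: 3 bis(2,6-dimethoxyphenyl) ether
Conditions: CuI (20 mol%), picolinic acid (40 mol%), K3PO4 (2 equiv), 1 (1.5 equiv), DMSO, 110 °C, argon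
Reagents that add atoms: none
Why: This is an Ullmann-type diaryl ether synthesis in which a picolinate-ligated phenoxide of monovalent copper engages the aryl iodide; the flanking methoxy groups are small and can coordinate copper, and excess phenol under argon should outrun phenol oxidation.

**Step 2**
Reactants: 3 bis(2,6-dimethoxyphenyl) ether; 4 bis(pinacolato)diboron
Product: 6 bis[2,6-dimethoxy-4-(4,4,5,5-tetramethyl-1,3,2-dioxaborolan-2-yl)phenyl] ether, via mono-boronate 5 (not isolated)
Conditions: [Ir(OMe)(cod)]2 (3 mol%), 4,4'-di-tert-butyl-2,2'-bipyridine (6 mol%), 4 (2.4 equiv), THF, 80 °C, sealed tube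
Reagents that add atoms: none
Why: Iridium-catalysed aromatic C–H borylation is ruled by sterics, so the tris(boryl)iridium catalyst should attack only C4–H on each ring, the one C–H with no ortho substituent, and the excess diboron should carry the mono-boronate on to the bis-boronate.

**Step 3**
Reactants: 6 bis[2,6-dimethoxy-4-(4,4,5,5-tetramethyl-1,3,2-dioxaborolan-2-yl)phenyl] ether; 7 tert-butyl acrylate
Product: 9 di-tert-butyl 3,3'-[oxybis(3,5-dimethoxy-4,1-phenylene)]dipropanoate, via mono-adduct 8 (not isolated)
Conditions: [Rh(OH)(cod)]2 (3 mol%), 7 (3 equiv), KOH (10 mol%), 1,4-dioxane/H2O 10:1, 80 °C, degassed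
Reagents that add atoms: none
Why: The hydroxo complex of monovalent rhodium takes the aryl group from each C4–B bond by transmetalation, the aryl–rhodium adds across the acrylate C=C with the aryl going to Cβ, and water protonates the oxa-π-allyl rhodium enolate at Cα, releasing the saturated ester and regenerating Rh–OH; the cycle runs once on each ring, through mono-adduct 8. The closest known reaction type is the Hayashi–Miyaura conjugate addition of arylboron reagents to acrylates, here supplied with boronates made directly by C–H borylation. No ring is closed and no stereocentre is created, because Cα and Cβ both end as CH2. The selectivity needed is protonation of the rhodium enolate ahead of β-hydride elimination (which would give the cinnamate) and ahead of protodeboronation; a phosphine-free, diene-ligated catalyst in a water-rich medium favours protonation. The C4 boronates have only hydrogen at C3 and C5, so transmetalation is not slowed by the crowded ether core, and the tert-butyl esters withstand the catalytic hydroxide.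

**Step 4**
Reactants: 9 di-tert-butyl 3,3'-[oxybis(3,5-dimethoxy-4,1-phenylene)]dipropanoate
Product: 11 apteniol E, via mono-tert-butyl ester 10 (not isolated)
Conditions: CF3CO2H/CH2Cl2 1:2, 0 °C to rt
Reagents that add atoms: none
Why: Acidolysis of tert-butyl esters by E1-type loss of the tert-butyl cation as 2-methylpropene leaves the aryl methyl ethers and the diaryl ether untouched, and the only free ring positions (C3, C5) are flanked on both sides and should resist tert-butylation.

**Compound list**

1 | 2,6-dimethoxyphenol | COc1cccc(OC)c1O | starting material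
2 | 2-iodo-1,3-dimethoxybenzene | COc1cccc(OC)c1I | starting material
3 | bis(2,6-dimethoxyphenyl) ether | COc1cccc(OC)c1Oc1c(OC)cccc1OC | intermediate
4 | bis(pinacolato)diboron | CC1(C)OB(OC1(C)C)B1OC(C)(C)C(C)(C)O1 | starting material
5 | 2-[4-(2,6-dimethoxyphenoxy)-3,5-dimethoxyphenyl]-4,4,5,5-tetramethyl-1,3,2-dioxaborolane (mono-boronate) | COc1cccc(OC)c1Oc1c(OC)cc(B2OC(C)(C)C(C)(C)O2)cc1OC | intermediate (not isolated)
6 | bis[2,6-dimethoxy-4-(4,4,5,5-tetramethyl-1,3,2-dioxaborolan-2-yl)phenyl] ether | COc1cc(B2OC(C)(C)C(C)(C)O2)cc(OC)c1Oc1c(OC)cc(B2OC(C)(C)C(C)(C)O2)cc1OC | intermediate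
7 | tert-butyl acrylate | C=CC(=O)OC(C)(C)C | starting material
8 | tert-butyl 3-{4-[2,6-dimethoxy-4-(4,4,5,5-tetramethyl-1,3,2-dioxaborolan-2-yl)phenoxy]-3,5-dimethoxyphenyl}propanoate (mono-adduct) | COc1cc(CCC(=O)OC(C)(C)C)cc(OC)c1Oc1c(OC)cc(B2OC(C)(C)C(C)(C)O2)cc1OC | intermediate (not isolated)
9 | di-tert-butyl 3,3'-[oxybis(3,5-dimethoxy-4,1-phenylene)]dipropanoate | COc1cc(CCC(=O)OC(C)(C)C)cc(OC)c1Oc1c(OC)cc(CCC(=O)OC(C)(C)C)cc1OC | intermediate
10 | 3-{4-[4-(3-tert-butoxy-3-oxopropyl)-2,6-dimethoxyphenoxy]-3,5-dimethoxyphenyl}propanoic acid (mono-tert-butyl ester) | COc1cc(CCC(=O)O)cc(OC)c1Oc1c(OC)cc(CCC(=O)OC(C)(C)C)cc1OC | intermediate (not isolated)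
11 | apteniol E, 3,3'-[oxybis(3,5-dimethoxy-4,1-phenylene)]dipropanoic acid | COc1cc(CCC(=O)O)cc(OC)c1Oc1c(OC)cc(CCC(=O)O)cc1OC | target

**Totals**

Total steps: 4. Longest linear sequence: 4 steps (1 → 3 → 6 → 9 → 11).

**Steps most likely to fail**

1. Step 1. Both partners carry two ortho substituents, so C–O bond formation at copper may be slower than hydrodeiodination of 2 and oxidative dimerisation of the electron-rich phenoxide, and little ether would form.
Fallback (from 1, back at 3): the union is moved from copper catalysis to nucleophilic aromatic substitution. The phenoxide of 1 (K2CO3, DMSO, about 120 °C) would displace the central methoxy group of commercial 1,2,3-trimethoxy-5-nitrobenzene (COc1cc(cc(OC)c1OC)[N+](=O)[O-]). That methoxy is para to the nitro group and twisted out of the ring plane by its neighbours, and addition–elimination through a Meisenheimer adduct would give 2-(2,6-dimethoxyphenoxy)-1,3-dimethoxy-5-nitrobenzene F1. Hydrogenation (H2, Pd/C, EtOAc) would give 4-(2,6-dimethoxyphenoxy)-3,5-dimethoxyaniline F2. Diazotisation (NaNO2, aq. HCl, 0 °C) followed by reduction of the diazonium salt with H3PO2 would remove the nitrogen and return to 3.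

2. Step 3. β-Hydride elimination from the rhodium alkyl or enolate (a Heck-type outcome on one or both arms) or protodeboronation may compete with protonation, giving mixtures at different oxidation levels or loss of an arm.
Fallback (from 6, back at 9): the elimination pathway is made the intended one. An oxidative boron-Heck reaction of 6 with 7 under divalent palladium (Pd(OAc)2, 2,9-dimethyl-1,10-phenanthroline, O2 1 atm, MeCN, 50 °C) would give di-tert-butyl (2E,2'E)-3,3'-[oxybis(3,5-dimethoxy-4,1-phenylene)]bis(prop-2-enoate) F3. Hydrogenation of both C=C bonds (H2, Pd/C, EtOAc) would return to 9. The same two C4–Cβ bonds are formed, one oxidation level higher.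

3. Step 2. Borylation may stall after one ring or stray to a C–H next to a small methoxy group, giving partly and wrongly borylated ethers that are hard to separate.
Fallback (from 1, back at 6): both boron sites are fixed by classical chemistry before the rings are joined.
- Para-bromination of 1 (N-bromosuccinimide, CHCl3, −45 °C to rt) would give 4-bromo-2,6-dimethoxyphenol F4.
- Its phenoxide (K2CO3, DMSO, about 120 °C) would displace the central methoxy group of 1,2,3-trimethoxy-5-nitrobenzene to give 5-bromo-2-(2,6-dimethoxy-4-nitrophenoxy)-1,3-dimethoxybenzene F5.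
- Chemoselective nitro reduction (H2, sulfided Pt/C, EtOAc) would give 4-(4-bromo-2,6-dimethoxyphenoxy)-3,5-dimethoxyaniline F6.
- Sandmeyer bromination (NaNO2, aq. HBr, 0 °C; then CuBr cat., 60 °C) would give bis(4-bromo-2,6-dimethoxyphenyl) ether F7.
- Double Miyaura borylation with 4 (PdCl2(dppf) cat., KOAc, 1,4-dioxane, 90 °C) would return to 6.

**Further compounds**

F1 | step 1 | 2-(2,6-dimethoxyphenoxy)-1,3-dimethoxy-5-nitrobenzene | COc1cccc(OC)c1Oc1c(OC)cc(cc1OC)[N+](=O)[O-]
F2 | step 1 | 4-(2,6-dimethoxyphenoxy)-3,5-dimethoxyaniline | COc1cccc(OC)c1Oc1c(OC)cc(N)cc1OC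
F3 | step 3 | di-tert-butyl (2E,2'E)-3,3'-[oxybis(3,5-dimethoxy-4,1-phenylene)]bis(prop-2-enoate) | COc1cc(/C=C/C(=O)OC(C)(C)C)cc(OC)c1Oc1c(OC)cc(/C=C/C(=O)OC(C)(C)C)cc1OC
F4 | step 2 | 4-bromo-2,6-dimethoxyphenol | COc1cc(Br)cc(OC)c1O
F5 | step 2 | 5-bromo-2-(2,6-dimethoxy-4-nitrophenoxy)-1,3-dimethoxybenzene | COc1cc(Br)cc(OC)c1Oc1c(OC)cc(cc1OC)[N+](=O)[O-]
F6 | step 2 | 4-(4-bromo-2,6-dimethoxyphenoxy)-3,5-dimethoxyaniline | COc1cc(Br)cc(OC)c1Oc1c(OC)cc(N)cc1OC
F7 | step 2 | bis(4-bromo-2,6-dimethoxyphenyl) ether | COc1cc(Br)cc(OC)c1Oc1c(OC)cc(Br)cc1OC
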